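The synthesis rests on opening the ten-membered carbocycle at the C1=C10 olefin (germacrane numbering). The feature exploited is C10. It is the olefinic partner of C1 and the common neighbour of carbinol C9 and acyloxymethyl C14, so retrosynthetically it is the central carbon of a 1,3-dicarbonyl unit. One amine-salt-catalysed Knoevenagel condensation with a C1 aldehyde makes the double bond and closes the ring. It also keeps C9 (ketone) and C14 (ester) distinguishable for later acylation. The precursor is an open-chain aldehyde β-keto ester. It already holds the Z C4=C5 olefin, stereocentres C6–C8, and the lactone masked as C6 and C12 silyl ethers beside the C11=C13 methylene.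

Key step: step 17

Remarks on the chemistry
- Numbering and abbreviations: germacrane numbering is used for every intermediate (C11=C13 methylene, C12 lactone carbon, C14 on C10, C15 on C4). TBS = tert-butyldimethylsilyl, TBDPS = tert-butyldiphenylsilyl, PMB = 4-methoxybenzyl.
- Source of C8: when C7 replaces the formyl carbon and C9 the ring CH2, the 8S centre of the target has the spatial arrangement of (R)-glyceraldehyde acetonide. The R (D-mannitol-derived) enantiomer is therefore required, since the S enantiomer would give the 8-epimer. The side-chain acid must be R.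
- Relative configuration: on the ten-membered ring O6 is trans to C11, while C11, O8 and O9 are mutually cis. In open-chain terms, O6/C8 is anti across the bond made in the fragment coupling, and O8/O9 is erythro.
- Allyl donor: 2-(bromomethyl)enoates that keep the C12 ester react through the allylmetal geometry with C8 trans to the ester, which favours the cis C6/C7 relationship. The donor is therefore reduced and silylated at C12 before coupling, so that it behaves as an ordinary γ-substituted allylchromium reagent.
- Design of the cyclisation precursor: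
  - O8 carries PMB, which can chelate during the C9 reduction and is removed last at neutral pH.
  - O6 carries TBS and O12 carries TBDPS, and both survive the two acid acetal cleavages.
  - The C14 ester is ethyl, a spectator group lost on reduction, because ethyl diazoacetate is the commercial reagent.
- Assumption: commercial neryl acetate, the acetate of nerol, is used with high Z purity.

Step 1
Reactants: 1 neryl acetate
Product: 2 6,7-epoxyneryl acetate
Conditions: mCPBA (1.05 equiv), CH2Cl2, 0 °C
Reagents that add atoms: mCPBA, O=C(OO)c1cccc(Cl)c1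
Why: Prilezhaev epoxidation selects the remote trisubstituted olefin because the other one is deactivated by the allylic acetate, and the racemic oxirane centre is destroyed in step 2.

Step 2
Reactants: 2 6,7-epoxyneryl acetate
Product: 3 (2Z)-3-methyl-6-oxohex-2-en-1-yl acetate
Conditions: H5IO6 (1.2 equiv), THF/H2O (10:1), 0 °C
Reagents that add atoms: none
Why: Periodic acid opens the oxirane and cleaves the resulting glycol (Malaprade-type cleavage) in one flask, releasing C1 as the aldehyde without touching the Z olefin or the acetate.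

Step 3
Reactants: 3 (2Z)-3-methyl-6-oxohex-2-en-1-yl acetate
Product: 5 (2Z)-6,6-dimethoxy-3-methylhex-2-en-1-ol, via acetal acetate 4 (not isolated)
Conditions: HC(OMe)3, p-TsOH·H2O (1 mol%), MeOH, rt; then K2CO3 (20 mol%), rt
Reagents that add atoms: trimethyl orthoformate, COC(OC)OC
Why: Acid-catalysed acetalisation driven by the orthoformate masks C1, and base-catalysed transesterification in the same methanol solution then frees the allylic alcohol.

Step 4
Reactants: 5 (2Z)-6,6-dimethoxy-3-methylhex-2-en-1-ol
Product: 6 (2Z)-6,6-dimethoxy-3-methylhex-2-enal (fragment A)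
Conditions: TEMPO (10 mol%), PhI(OAc)2 (1.1 equiv), CH2Cl2, 0 °C
Reagents that add atoms: none
Why: Oxoammonium oxidation of the primary allylic alcohol is mild enough to keep both the Z geometry of this neral-type enal and the acetal.

Step 5
Reactants: 7 (R)-2,2-dimethyl-1,3-dioxolane-4-carbaldehyde; 8 methyl acrylate
Product: 9 methyl 2-{[(4R)-2,2-dimethyl-1,3-dioxolan-4-yl](hydroxy)methyl}prop-2-enoate (both carbinol epimers)
Conditions: DABCO (0.5 equiv), 1,4-dioxane/H2O (1:1), rt
Reagents that add atoms: none
Why: The Morita–Baylis–Hillman reaction joins C7 to C11, the carbinol epimers need no separation because C7 becomes sp2 in step 6, and C8 keeps the configuration of 7.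

Step 6
Reactants: 9 Morita–Baylis–Hillman adduct
Product: 10 methyl (2Z)-2-(bromomethyl)-3-[(4S)-2,2-dimethyl-1,3-dioxolan-4-yl]prop-2-enoate
Conditions: NBS, Me2S, CH2Cl2, 0 °C to rt
Reagents that add atoms: N-bromosuccinimide, O=C1CCC(=O)N1Br
Why: The sulfonium salt made from NBS and Me2S activates the hydroxyl and bromide enters by SN2' displacement, giving the conjugated Z bromide under neutral conditions that spare the acetonide.

Step 7
Reactants: 10 bromo ester
Product: 11 (2Z)-2-(bromomethyl)-3-[(4S)-2,2-dimethyl-1,3-dioxolan-4-yl]prop-2-en-1-ol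
Conditions: i-Bu2AlH (2.2 equiv), CH2Cl2, −78 °C
Reagents that add atoms: none
Why: 1,2-Reduction of the enoate at low temperature is faster than attack on the allylic bromide, brings C12 to the oxidation level needed in the cyclisation precursor, and removes the ester that would bias the allylmetal geometry towards the cis C6/C7 series.

Step 8
Reactants: 11 bromo alcohol
Product: 12 TBDPS ether of 11 (fragment B)
Conditions: TBDPSCl, imidazole, CH2Cl2, 0 °C, short reaction time
Reagents that add atoms: tert-butyl(chloro)diphenylsilane, CC(C)(C)[Si](Cl)(c1ccccc1)c1ccccc1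
Why: Silylation of the unhindered primary alcohol is faster than N-alkylation of imidazole by the bromide, and the acid-stable TBDPS group is chosen to outlast the later acetal cleavages.

Step 9
Reactants: 6 fragment A enal; 12 fragment B bromide
Product: 14 seco alcohol (6R,7S,8S): C1 dimethyl acetal; 4Z; 6-OH; 12-OTBDPS; 8,9-O-isopropylidene, via allylchromium reagent 13 (not isolated)
Conditions: CrCl2 (4 equiv), THF, 0 °C to rt, 6 and 12 added together
Reagents that add atoms: none
Why: In this Nozaki–Hiyama allylation the allylchromium species equilibrates to the geometry with C8 trans to CH2Cr and adds through C7 in a closed chair transition state with both large groups equatorial (O6/C8 anti, the future trans-lactone relationship), while allylic 1,3-strain keeps H8 in the olefin plane so that the aldehyde approaches anti to the C8–C9 bond with O8 pointing outwards, which fixes C7 relative to C8.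

Step 10
Reactants: 14 seco alcohol
Product: 15 6-O-TBS ether of 14 (6R,7R,8S)
Conditions: TBSOTf (1.2 equiv), 2,6-lutidine, CH2Cl2, −78 °C
Reagents that add atoms: tert-butyldimethylsilyl triflate, CC(C)(C)[Si](C)(C)OS(=O)(=O)C(F)(F)F
Why: Silyl triflate silylation of the hindered secondary allylic alcohol is much faster at −78 °C than activation of the two acetals.

Step 11
Reactants: 15 6-O-TBS ether
Product: 16 8,9-diol (6R,7R,8S)
Conditions: PPTS (20 mol%), MeOH, 40 °C; Et3N quench before evaporation
Reagents that add atoms: none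
Why: Acid-catalysed methanolysis removes the terminal ketal while the C1 dimethyl acetal only undergoes degenerate exchange with the solvent and the secondary TBS and TBDPS ethers are too robust to be cleaved.

Step 12
Reactants: 16 8,9-diol
Product: 17 8,9-O-(4-methoxybenzylidene) acetal (6R,7R,8S; both acetal epimers)
Conditions: 4-MeOC6H4CH(OMe)2 (1.5 equiv), PPTS (5 mol%), CH2Cl2, rt
Reagents that add atoms: 4-methoxybenzaldehyde dimethyl acetal, COc1ccc(cc1)C(OC)OC
Why: Transacetalisation succeeds because the aryl acetal ionises far more readily than the aliphatic C1 acetal, so only the benzylidene unit is transferred to the diol.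

Step 13
Reactants: 17 4-methoxybenzylidene acetal
Product: 18 8-O-PMB 9-alcohol (6R,7R,8S)
Conditions: i-Bu2AlH (3 equiv), CH2Cl2, −78 to −20 °C
Reagents that add atoms: none
Why: In this regioselective reductive acetal opening aluminium binds the less hindered O9, so the benzylic oxocarbenium ion stays on O8 and is reduced, leaving PMB on C8 and the primary C9 alcohol free.

Step 14
Reactants: 18 8-O-PMB 9-alcohol
Product: 19 8-O-PMB C9 aldehyde (6R,7R,8S)
Conditions: Dess–Martin periodinane, pyridine, CH2Cl2, 0 °C
Reagents that add atoms: none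
Why: Dess–Martin oxidation with pyridine buffering gives the α-alkoxy aldehyde without enolisation, so C8 is not epimerised.

Step 15
Reactants: 19 C9 aldehyde; 20 ethyl diazoacetate
Product: 21 C9-keto C14-ethyl ester with C1 dimethyl acetal (6R,7R,8S)
Conditions: SnCl2 (15 mol%), CH2Cl2, rt
Reagents that add atoms: none
Why: In the Roskamp homologation the diazo carbon (C10) attacks the SnCl2-activated aldehyde and a 1,2-hydride shift with loss of N2 gives the β-keto ester directly under non-basic conditions that leave C8 intact.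

Step 16
Reactants: 21 β-keto ester acetal
Product: 22 seco β-keto ester with C1 aldehyde (6R,7R,8S)
Conditions: PPTS (20 mol%), acetone/H2O (10:1), 40 °C
Reagents that add atoms: water, O
Why: Mild acid hydrolysis of the acyclic acetal, which is far more labile than the secondary TBS, TBDPS and PMB ethers, unmasks the C1 aldehyde as the last operation before ring closure.

Step 17
Reactants: 22 seco β-keto ester with C1 aldehyde
Product: 25 ten-membered alkylidene β-keto ester (4Z; C2 cis to C9; 6R,7R,8S), via iminium ion 23 (not isolated), via Mannich base 24 (not isolated)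
Conditions: piperidine (0.5 equiv), AcOH (0.5 equiv), 4 Å MS, toluene, 40 °C, 22 added over 12 h (final 1 mM)
Reagents that add atoms: none
Why: Piperidine turns the C1 aldehyde into iminium ion 23, the enol of the β-keto ester attacks it through C10 to give Mannich base 24, and E1cB loss of piperidine delivers the alkylidene β-keto ester, the closest known reaction type being the intramolecular Knoevenagel condensation of β-keto esters with aldehydes used for macrocycles. The carbocycle closes in a 10-exo-trig mode (the C=N bond lies outside the forming ring), helped by the Z C4=C5 olefin and the three contiguous branched centres C6–C8, which fold the chain. No stereocentre is created. Ring closure must beat oligomerisation, which is secured by slow addition to high dilution and by the reversibility of every step before dehydration. The olefin geometry is secured because reversible conjugate addition of piperidine equilibrates the doubly activated double bond to the less strained isomer with C2 cis to C9. C8 does not epimerise because the buffered amine salt acts on the far more acidic C10 methylene rather than enolising the ketone towards C8, and the nucleophile has no β-leaving group that could be eliminated.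

Step 18
Reactants: 25 alkylidene β-keto ester
Product: 26 9-alcohol (6R,7R,8S,9R)
Conditions: Zn(BH4)2, Et2O, −40 °C
Reagents that add atoms: none
Why: In this chelation-controlled 1,2-reduction divalent zinc ties the C9 carbonyl oxygen to the PMB ether oxygen on C8 in a five-membered chelate and hydride arrives from the open peripheral face on the side of H8, giving the erythro (ring-cis) 9R alcohol.

Step 19
Reactants: 26 9-alcohol
Product: 27 9,14-diol (6R,7R,8S,9R)
Conditions: i-Bu2AlH (4 equiv), CH2Cl2, −78 °C
Reagents that add atoms: none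
Why: After deprotonating C9–OH, i-Bu2AlH reduces the α,β-unsaturated ester in 1,2 fashion to the C14 allylic alcohol while ethers and silyl ethers are inert.

Step 20
Reactants: 27 9,14-diol; 28 (R)-2-methylbutanoic acid
Product: 29 14-O-[(2R)-2-methylbutanoyl] 9-alcohol (6R,7R,8S,9R)
Conditions: DCC (1.05 equiv), DMAP (10 mol%), CH2Cl2, −10 to 0 °C
Reagents that add atoms: none
Why: Steglich esterification at low temperature acylates the unhindered primary allylic C14–OH in preference to the flanked secondary C9–OH, and the α-stereocentre of 28 is retained because no ketene-forming conditions are used.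

Step 21
Reactants: 29 14-ester 9-alcohol
Product: 30 9-acetate (6R,7R,8S,9R)
Conditions: Ac2O, pyridine, DMAP (cat.), CH2Cl2, 0 °C to rt
Reagents that add atoms: acetic anhydride, CC(=O)OC(C)=O
Why: DMAP-catalysed acetylation meets only one free hydroxyl and is run directly after step 20 so that 14-to-9 acyl migration has no time to occur.

Step 22
Reactants: 30 9-acetate
Product: 31 6,12-diol (6R,7S,8S,9R)
Conditions: HF·pyridine, pyridine, THF, 0 °C to rt
Reagents that add atoms: none
Why: Buffered fluoride desilylation removes both silyl ethers while the two esters and the PMB ether, which must still block O8, survive.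

Step 23
Reactants: 31 6,12-diol
Product: 34 8-O-PMB α-methylene-γ-butyrolactone (6R,7S,8S,9R), via hydroxy enal 32 (not isolated), via lactol 33 (not isolated)
Conditions: TEMPO (20 mol%), PhI(OAc)2 (3 equiv), CH2Cl2, rt
Reagents that add atoms: none
Why: In this oxidative lactonisation the oxoammonium salt takes the primary allylic C12–OH to enal 32, C6–OH closes lactol 33 and a second oxidation gives the lactone, whose trans fusion follows from C6 and C7 and whose 8,12-isomer cannot form because O8 is blocked.

Step 24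
Reactants: 34 8-O-PMB lactone
Product: 35 target CNP0005248.2 (6R,7R,8S,9R,2'R)
Conditions: DDQ (1.5 equiv), CH2Cl2/pH 7 buffer (NaH2PO4/Na2HPO4), 0 °C
Reagents that add atoms: none
Why: Oxidative PMB cleavage proceeds by hydride abstraction from the electron-rich benzylic position at neutral pH, so neither acetate migration from O9 to O8 nor translactonisation is triggered.

Compound list
1 | neryl acetate, (2Z)-3,7-dimethylocta-2,6-dien-1-yl acetate | CC(C)=CCC/C(C)=C\COC(C)=O | starting material
2 | 6,7-epoxyneryl acetate (racemic oxirane) | CC1(C)OC1CC/C(C)=C\COC(C)=O | intermediate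
3 | (2Z)-3-methyl-6-oxohex-2-en-1-yl acetate | O=CCC/C(C)=C\COC(C)=O | intermediate
4 | (2Z)-6,6-dimethoxy-3-methylhex-2-en-1-yl acetate | COC(OC)CC/C(C)=C\COC(C)=O | intermediate
5 | (2Z)-6,6-dimethoxy-3-methylhex-2-en-1-ol | COC(OC)CC/C(C)=C\CO | intermediate
6 | (2Z)-6,6-dimethoxy-3-methylhex-2-enal (fragment A) | COC(OC)CC/C(C)=C\C=O | intermediate
7 | (R)-2,2-dimethyl-1,3-dioxolane-4-carbaldehyde | O=C[C@H]1COC(C)(C)O1 | starting material
8 | methyl acrylate | C=CC(=O)OC | starting material
9 | methyl 2-{[(4R)-2,2-dimethyl-1,3-dioxolan-4-yl](hydroxy)methyl}prop-2-enoate (carbinol epimers) | C=C(C(=O)OC)C(O)[C@H]1COC(C)(C)O1 | intermediate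
10 | methyl (2Z)-2-(bromomethyl)-3-[(4S)-2,2-dimethyl-1,3-dioxolan-4-yl]prop-2-enoate | BrC/C(C(=O)OC)=C\[C@H]1COC(C)(C)O1 | intermediate
11 | (2Z)-2-(bromomethyl)-3-[(4S)-2,2-dimethyl-1,3-dioxolan-4-yl]prop-2-en-1-ol | BrC/C(CO)=C\[C@H]1COC(C)(C)O1 | intermediate
12 | TBDPS ether of 11 (fragment B) | BrC/C(CO[Si](c1ccccc1)(c1ccccc1)C(C)(C)C)=C\[C@H]1COC(C)(C)O1 | intermediate
13 | (E)-allylchromium dichloride from 12 (C8 trans to CH2Cr, trivalent chromium, solvated) | Cl[Cr](Cl)C/C(CO[Si](c1ccccc1)(c1ccccc1)C(C)(C)C)=C/[C@H]1COC(C)(C)O1 | intermediate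
14 | seco alcohol (6R,7S,8S): C1 dimethyl acetal, 4Z, 6-OH, 12-OTBDPS, 8,9-acetonide | COC(OC)CC/C(C)=C\[C@@H](O)[C@H](C(=C)CO[Si](c1ccccc1)(c1ccccc1)C(C)(C)C)[C@H]1COC(C)(C)O1 | intermediate
15 | 6-O-TBS ether of 14 (6R,7R,8S) | COC(OC)CC/C(C)=C\[C@@H](O[Si](C)(C)C(C)(C)C)[C@H](C(=C)CO[Si](c1ccccc1)(c1ccccc1)C(C)(C)C)[C@H]1COC(C)(C)O1 | intermediate
16 | 8,9-diol (6R,7R,8S) | COC(OC)CC/C(C)=C\[C@@H](O[Si](C)(C)C(C)(C)C)[C@H](C(=C)CO[Si](c1ccccc1)(c1ccccc1)C(C)(C)C)[C@H](O)CO | intermediate
17 | 8,9-O-(4-methoxybenzylidene) acetal (6R,7R,8S, acetal epimers) | COC(OC)CC/C(C)=C\[C@@H](O[Si](C)(C)C(C)(C)C)[C@H](C(=C)CO[Si](c1ccccc1)(c1ccccc1)C(C)(C)C)[C@H]1COC(c2ccc(OC)cc2)O1 | intermediate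
18 | 8-O-PMB 9-alcohol (6R,7R,8S) | COC(OC)CC/C(C)=C\[C@@H](O[Si](C)(C)C(C)(C)C)[C@H](C(=C)CO[Si](c1ccccc1)(c1ccccc1)C(C)(C)C)[C@H](OCc1ccc(OC)cc1)CO | intermediate
19 | 8-O-PMB C9 aldehyde (6R,7R,8S) | COC(OC)CC/C(C)=C\[C@@H](O[Si](C)(C)C(C)(C)C)[C@H](C(=C)CO[Si](c1ccccc1)(c1ccccc1)C(C)(C)C)[C@H](OCc1ccc(OC)cc1)C=O | intermediate
20 | ethyl diazoacetate | CCOC(=O)C=[N+]=[N-] | starting material
21 | C9-keto C14-ethyl ester with C1 dimethyl acetal (6R,7R,8S) | COC(OC)CC/C(C)=C\[C@@H](O[Si](C)(C)C(C)(C)C)[C@H](C(=C)CO[Si](c1ccccc1)(c1ccccc1)C(C)(C)C)[C@H](OCc1ccc(OC)cc1)C(=O)CC(=O)OCC | intermediate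
22 | seco β-keto ester with C1 aldehyde (6R,7R,8S), precursor of the key step | O=CCC/C(C)=C\[C@@H](O[Si](C)(C)C(C)(C)C)[C@H](C(=C)CO[Si](c1ccccc1)(c1ccccc1)C(C)(C)C)[C@H](OCc1ccc(OC)cc1)C(=O)CC(=O)OCC | intermediate
23 | C1 piperidinium iminium acetate of 22 | CC(=O)[O-].C(=[N+]1CCCCC1)CC/C(C)=C\[C@@H](O[Si](C)(C)C(C)(C)C)[C@H](C(=C)CO[Si](c1ccccc1)(c1ccccc1)C(C)(C)C)[C@H](OCc1ccc(OC)cc1)C(=O)CC(=O)OCC | intermediate
24 | ten-membered Mannich base, 1-piperidino keto ester (C1 and C10 epimers) | CC(C)(C)[Si](C)(C)O[C@@H]1/C=C(/C)CCC(N2CCCCC2)C(C(=O)OCC)C(=O)[C@@H](OCc2ccc(OC)cc2)[C@H]1C(=C)CO[Si](c2ccccc2)(c2ccccc2)C(C)(C)C | intermediate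
25 | ten-membered alkylidene β-keto ester (4Z, C2 cis to C9, 6R,7R,8S), product of the key step | CC(C)(C)[Si](C)(C)O[C@@H]1/C=C(/C)CC/C=C(/C(=O)OCC)C(=O)[C@@H](OCc2ccc(OC)cc2)[C@H]1C(=C)CO[Si](c2ccccc2)(c2ccccc2)C(C)(C)C | intermediate
26 | 9-alcohol (6R,7R,8S,9R) | CC(C)(C)[Si](C)(C)O[C@@H]1/C=C(/C)CC/C=C(/C(=O)OCC)[C@@H](O)[C@@H](OCc2ccc(OC)cc2)[C@H]1C(=C)CO[Si](c2ccccc2)(c2ccccc2)C(C)(C)C | intermediate
27 | 9,14-diol (6R,7R,8S,9R) | CC(C)(C)[Si](C)(C)O[C@@H]1/C=C(/C)CC/C=C(/CO)[C@@H](O)[C@@H](OCc2ccc(OC)cc2)[C@H]1C(=C)CO[Si](c2ccccc2)(c2ccccc2)C(C)(C)C | intermediate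
28 | (R)-2-methylbutanoic acid | CC[C@@H](C)C(=O)O | starting material
29 | 14-O-[(2R)-2-methylbutanoyl] 9-alcohol | CC(C)(C)[Si](C)(C)O[C@@H]1/C=C(/C)CC/C=C(/COC(=O)[C@H](C)CC)[C@@H](O)[C@@H](OCc2ccc(OC)cc2)[C@H]1C(=C)CO[Si](c2ccccc2)(c2ccccc2)C(C)(C)C | intermediate
30 | 9-acetate of 29 | CC(C)(C)[Si](C)(C)O[C@@H]1/C=C(/C)CC/C=C(/COC(=O)[C@H](C)CC)[C@@H](OC(C)=O)[C@@H](OCc2ccc(OC)cc2)[C@H]1C(=C)CO[Si](c2ccccc2)(c2ccccc2)C(C)(C)C | intermediate
31 | 6,12-diol (6R,7S,8S,9R) | O[C@@H]1/C=C(/C)CC/C=C(/COC(=O)[C@H](C)CC)[C@@H](OC(C)=O)[C@@H](OCc2ccc(OC)cc2)[C@H]1C(=C)CO | intermediate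
32 | 6-hydroxy C12 enal | O[C@@H]1/C=C(/C)CC/C=C(/COC(=O)[C@H](C)CC)[C@@H](OC(C)=O)[C@@H](OCc2ccc(OC)cc2)[C@H]1C(=C)C=O | intermediate
33 | 6,12-lactol (C12 epimers) | C=C1C(O)O[C@@H]2/C=C(/C)CC/C=C(/COC(=O)[C@H](C)CC)[C@@H](OC(C)=O)[C@@H](OCc3ccc(OC)cc3)[C@@H]12 | intermediate
34 | 8-O-PMB α-methylene-γ-butyrolactone (6R,7S,8S,9R) | C=C1C(=O)O[C@@H]2/C=C(/C)CC/C=C(/COC(=O)[C@H](C)CC)[C@@H](OC(C)=O)[C@@H](OCc3ccc(OC)cc3)[C@@H]12 | intermediate
35 | CNP0005248.2 (6R,7R,8S,9R,2'R) | C=C1C(=O)O[C@@H]2/C=C(/C)CC/C=C(/COC(=O)[C@H](C)CC)[C@@H](OC(C)=O)[C@@H](O)[C@@H]12 | target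

Total step count: 24.
Longest linear sequence: 20 steps. This is steps 1–4 followed by 9–24, and the branch through steps 5–8 is equally long.

Steps most likely to fail

Step 17, ring closure. Intermolecular condensation may outrun the ten-membered closure, or the new olefin may drift out of conjugation towards C1=C2 under the amine. The fallback sets out from 21 and uses the C1 acetal itself as the electrophile.
- TMSCl/Et3N converts the β-keto ester into the silyl enol ether F1.
- Catalytic TMSOTf in CH2Cl2 at −78 °C under high dilution ionises the acetal. An irreversible intramolecular Mukaiyama aldol-type addition to the oxocarbenium ion then closes the ring to the β-methoxy keto ester F2.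
- DBU removes methanol by E1cB elimination, and the route is rejoined at 25.

Step 9, fragment coupling. The anti simple diastereoselection may erode through a competing chair with C8 axial. The allylmetal may also be partly lost by vinylogous elimination of the C8 oxygen. The fallback sets out from 6 and 12, keeps the coupling, and corrects C6 afterwards by substitution.
- The separated C6 epimer of the seco alcohol F3 is treated with 4-nitrobenzoic acid, PPh3 and DIAD. In this Mitsunobu reaction SN2' is blocked by the fully substituted C4, and the product is the inverted 6R 4-nitrobenzoate F4.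
- K2CO3/MeOH removes the ester, and the material returns to the route at 14.

Step 18, C9 reduction. Hydride may be delivered to the wrong carbonyl face if the ring conformation overrides the chelate, and conjugate reduction of the doubly activated olefin may compete. The fallback sets out from 25 and deliberately goes through the other epimer.
- Non-chelating NaBH4/CeCl3·7H2O in MeOH at −78 °C gives the 9S alcohol F5.
- i-Bu2AlH gives the 9-epi diol F6.
- Steglich esterification with 28 gives the 9-epi 14-ester F7.
- A Mitsunobu reaction with AcOH, PPh3 and DIAD inverts C9 while installing the acetate, and the route is rejoined at 30.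

Further compounds
F1 | step 17 | trimethylsilyl enol ether of 21 (enol geometry open) | COC(OC)CC/C(C)=C\[C@@H](O[Si](C)(C)C(C)(C)C)[C@H](C(=C)CO[Si](c1ccccc1)(c1ccccc1)C(C)(C)C)[C@H](OCc1ccc(OC)cc1)C(O[Si](C)(C)C)=CC(=O)OCC
F2 | step 17 | ten-membered 1-methoxy keto ester (C1 and C10 epimers) | CC(C)(C)[Si](C)(C)O[C@@H]1/C=C(/C)CCC(OC)C(C(=O)OCC)C(=O)[C@@H](OCc2ccc(OC)cc2)[C@H]1C(=C)CO[Si](c2ccccc2)(c2ccccc2)C(C)(C)C
F3 | step 9 | C6 epimer of 14 (6S,7S,8S) | COC(OC)CC/C(C)=C\[C@H](O)[C@H](C(=C)CO[Si](c1ccccc1)(c1ccccc1)C(C)(C)C)[C@H]1COC(C)(C)O1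
F4 | step 9 | 6-O-(4-nitrobenzoate) of 14 (6R,7S,8S) | COC(OC)CC/C(C)=C\[C@@H](OC(=O)c1ccc(cc1)[N+](=O)[O-])[C@H](C(=C)CO[Si](c1ccccc1)(c1ccccc1)C(C)(C)C)[C@H]1COC(C)(C)O1
F5 | step 18 | C9 epimer of 26 (9S) | CC(C)(C)[Si](C)(C)O[C@@H]1/C=C(/C)CC/C=C(/C(=O)OCC)[C@H](O)[C@@H](OCc2ccc(OC)cc2)[C@H]1C(=C)CO[Si](c2ccccc2)(c2ccccc2)C(C)(C)C
F6 | step 18 | C9 epimer of 27 (9S) | CC(C)(C)[Si](C)(C)O[C@@H]1/C=C(/C)CC/C=C(/CO)[C@H](O)[C@@H](OCc2ccc(OC)cc2)[C@H]1C(=C)CO[Si](c2ccccc2)(c2ccccc2)C(C)(C)C
F7 | step 18 | C9 epimer of 29 (9S) | CC(C)(C)[Si](C)(C)O[C@@H]1/C=C(/C)CC/C=C(/COC(=O)[C@H](C)CC)[C@H](O)[C@@H](OCc2ccc(OC)cc2)[C@H]1C(=C)CO[Si](c2ccccc2)(c2ccccc2)C(C)(C)C
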